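The butenolide (ring atoms O1, C2 carbonyl, C3 methyl, C4 carboxyl, C5) is disconnected at the C5–H bond and the O1–C2 lactone bond. The lone stereocentre, C5, carries the ring oxygen of a γ-hydroxy acid; one oxidation level higher it is the hemiketal carbon of a 5-hydroxybutenolide, whose enantiomers exchange through an achiral open-chain γ-keto acid. One asymmetric transfer hydrogenation should reduce that ketone from one face and let the (R)-hydroxy acid relactonise, so the stereocentre, the ring and the target arise in a single operation. The precursor is the unprotected racemic lactol diacid, reached by singlet-oxygen opening of a Feist–Benary furan.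

Key step: step 5

Assumption: the sense of induction is assigned by the aryl alkyl ketone model with the C4 vinyl group in the aryl role, so the (R,R)-ligand is taken to give (R) at C5; if the opposite sense were found, the (S,S)-ligand would be used with no other change.

Step 1
Reactants: 1 hexadecanedioic acid monomethyl ester; 2 2,2-dimethyl-1,3-dioxane-4,6-dione (Meldrum's acid)
Product: 4 dimethyl 3-oxooctadecanedioate, via acyl Meldrum's acid 3 (not isolated)
Conditions: DCC, DMAP, CH2Cl2, 0 °C to rt; filter, aq. KHSO4 wash; then MeOH, reflux
Reagents that add atoms: methanol, CO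
Why: Carbodiimide activation should let the free acid terminus C-acylate Meldrum's acid, and methanolysis of adduct 3 with loss of acetone and CO2 is the standard two-carbon homologation of an acid to a β-keto ester, the distal methyl ester being inert.

Step 2
Reactants: 4 dimethyl 3-oxooctadecanedioate; 5 chloroacetone
Product: 7 methyl 2-(15-methoxy-15-oxopentadecyl)-4-methylfuran-3-carboxylate, via hydroxydihydrofuran 6 (not isolated)
Conditions: pyridine, 60 °C; then TsOH·H2O (cat.), toluene, 80 °C
Reagents that add atoms: none
Why: Feist–Benary furan synthesis, in which aldol addition of the active methylene to the chloroacetone carbonyl, enol O-alkylation at CH2Cl and acid-promoted dehydration of 6 should place the chain at furan C2, the ester at C3, methyl at C4 and hydrogen at C5.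

Step 3
Reactants: 7 methyl 2-(15-methoxy-15-oxopentadecyl)-4-methylfuran-3-carboxylate
Product: 8 2-(14-carboxytetradecyl)-4-methylfuran-3-carboxylic acid
Conditions: KOH, MeOH/THF/H2O, reflux; then aq. HCl to pH 2, 0 °C
Reagents that add atoms: potassium hydroxide (aqueous; hydroxide supplies the new carboxyl oxygens), [K+].[OH-]
Why: Plain saponification of both methyl esters on the robust aromatic furan, carried out here because no stereocentre exists yet, with heating to overcome the flanked 3-furoate.

Step 4
Reactants: 8 2-(14-carboxytetradecyl)-4-methylfuran-3-carboxylic acid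
Product: 10 racemic 2-(14-carboxytetradecyl)-2-hydroxy-4-methyl-5-oxo-2,5-dihydrofuran-3-carboxylic acid, via furan endoperoxide 9 (not isolated)
Conditions: O2, hν (visible), tetraphenylporphyrin (cat.), iPr2NEt, CH2Cl2, −78 °C to rt; then aq. HCl (pH 2)
Reagents that add atoms: dioxygen (as singlet oxygen), O=O
Why: Singlet oxygen should add [4+2] across furan C2/C5 and the amine should remove the only bridgehead hydrogen of 9 with O–O cleavage (Kornblum–DeLaMare rearrangement), which puts the lactone carbonyl at the former C5 and the hemiketal at the chain-bearing carbon, so only one regioisomer is possible and the new lactol carbon is formed racemic and labile.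

Step 5
Reactants: 10 racemic 2-(14-carboxytetradecyl)-2-hydroxy-4-methyl-5-oxo-2,5-dihydrofuran-3-carboxylic acid
Product: 13 (R)-2-(14-carboxytetradecyl)-4-methyl-5-oxo-2,5-dihydrofuran-3-carboxylic acid, via open keto triacid 11 (not isolated), via (R)-hydroxy triacid 12 (not isolated)
Conditions: RuCl(p-cymene)[(R,R)-TsDPEN] (cat.), HCO2H/Et3N (5:2), EtOAc, 30–40 °C; then aq. HCl, crystallisation
Reagents that add atoms: none
Why: Proposed new method: in the formic acid–triethylamine medium lactol 10 should stand in fast ring–chain exchange with the achiral keto acid 11, whose ketone accepts hydride from ruthenium and a proton from the ligand NH in a concerted outer-sphere transition state; the closest known reaction type is the transfer hydrogenation of γ-keto acids and of 2-acylbenzoic acids with this catalyst family, which gives γ-lactones and phthalides, and the untested element is the tetrasubstituted, doubly carboxylated alkene beside the ketone. The resulting hydroxy acid 12 should close the ring O1–C2–C3–C4–C5 through the O1–C2 bond by 5-exo-trig acyl substitution, because the C3 carboxyl is locked cis to the carbinol across C3=C4. The configuration at C5 is controlled by the (R,R)-TsDPEN ligand, which should seat the planar vinyl substituent under the p-cymene ring and turn the alkyl chain outwards, as it does with aryl alkyl ketones. Stereoconvergence requires only that both enantiomers of 10 reach 11, which the pseudo-acid equilibrium guarantees since 11 has no stereocentre. Reduction of C=O in preference to C3=C4 is secured by the alkene being fully substituted and, as a dicarboxylate, a poor hydride acceptor. The acidic medium and work-up keep the base-sensitive C5–H of 13 from racemising.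

Compound list
1 | hexadecanedioic acid monomethyl ester (16-methoxy-16-oxohexadecanoic acid) | COC(=O)CCCCCCCCCCCCCCC(=O)O | starting material
2 | 2,2-dimethyl-1,3-dioxane-4,6-dione (Meldrum's acid) | CC1(C)OC(=O)CC(=O)O1 | starting material
3 | 5-(1-hydroxy-16-methoxy-16-oxohexadecylidene)-2,2-dimethyl-1,3-dioxane-4,6-dione (acyl Meldrum's acid, enol form, not isolated) | COC(=O)CCCCCCCCCCCCCCC(O)=C1C(=O)OC(C)(C)OC1=O | intermediate
4 | dimethyl 3-oxooctadecanedioate | COC(=O)CC(=O)CCCCCCCCCCCCCCC(=O)OC | intermediate
5 | chloroacetone | CC(=O)CCl | starting material
6 | racemic methyl 4-hydroxy-2-(15-methoxy-15-oxopentadecyl)-4-methyl-4,5-dihydrofuran-3-carboxylate (not isolated) | COC(=O)C1=C(CCCCCCCCCCCCCCC(=O)OC)OCC1(C)O | intermediate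
7 | methyl 2-(15-methoxy-15-oxopentadecyl)-4-methylfuran-3-carboxylate | COC(=O)c1c(C)coc1CCCCCCCCCCCCCCC(=O)OC | intermediate
8 | 2-(14-carboxytetradecyl)-4-methylfuran-3-carboxylic acid | Cc1coc(CCCCCCCCCCCCCCC(=O)O)c1C(=O)O | intermediate
9 | racemic 1-(14-carboxytetradecyl)-5-methyl-2,3,7-trioxabicyclo[2.2.1]hept-5-ene-6-carboxylic acid (furan endoperoxide, not isolated) | CC1=C(C(=O)O)C2(CCCCCCCCCCCCCCC(=O)O)OOC1O2 | intermediate
10 | racemic 2-(14-carboxytetradecyl)-2-hydroxy-4-methyl-5-oxo-2,5-dihydrofuran-3-carboxylic acid (lactol, precursor of the key step) | CC1=C(C(=O)O)C(O)(CCCCCCCCCCCCCCC(=O)O)OC1=O | intermediate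
11 | (E)-2-(15-carboxypentadecanoyl)-3-methylbut-2-enedioic acid (open keto triacid, achiral, not isolated) | C/C(C(=O)O)=C(\C(=O)O)C(=O)CCCCCCCCCCCCCCC(=O)O | intermediate
12 | (R,E)-2-(15-carboxy-1-hydroxypentadecyl)-3-methylbut-2-enedioic acid (hydroxy triacid, not isolated) | C/C(C(=O)O)=C(\C(=O)O)[C@H](O)CCCCCCCCCCCCCCC(=O)O | intermediate
13 | (R)-2-(14-carboxytetradecyl)-4-methyl-5-oxo-2,5-dihydrofuran-3-carboxylic acid | CC1=C(C(=O)O)[C@@H](CCCCCCCCCCCCCCC(=O)O)OC1=O | target

Total step count: 5
Longest linear sequence: 5 steps (1 → 4 → 7 → 8 → 10 → 13)

Steps most likely to fail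

Step 5 (the step labelled as new). The hydride may add with poor facial selectivity, or too slowly to a hindered ketone twisted out of conjugation, or conjugate reduction of C3=C4 may compete. Fallback by known chemistry, setting out from 10: NaBH4 in aqueous NaOH at 0 °C should reduce the ring-opened keto carboxylate to racemic (E)-2-(15-carboxy-1-hydroxypentadecyl)-3-methylbut-2-enedioic acid F1. On acidification to pH 1 this should lactonise to racemic 2-(14-carboxytetradecyl)-4-methyl-5-oxo-2,5-dihydrofuran-3-carboxylic acid F2. Preparative chromatography on a chiral stationary phase (supercritical CO2/MeOH with formic acid) should then deliver the (R)-enantiomer, rejoining the route at 13, and set aside (S)-2-(14-carboxytetradecyl)-4-methyl-5-oxo-2,5-dihydrofuran-3-carboxylic acid F3.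

Step 2. C-alkylation of the keto ester by chloroacetone followed by Paal–Knorr closure would divert material to the 2,5-disubstituted furan, and N-alkylation of pyridine may consume the halo ketone. Fallback, setting out from 4: treatment with dimethyl(prop-2-yn-1-yl)sulfonium bromide and NaOMe in MeOH at reflux is a different furan annulation. The keto ester enolate adds to the allenylsulfonium salt formed in the flask, and enol O-alkylation with loss of dimethyl sulfide should give methyl 2-(15-methoxy-15-oxopentadecyl)-4-methylidene-4,5-dihydrofuran-3-carboxylate F4. Its tautomerisation to the aromatic furan rejoins the route at 7 with the same substitution pattern.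

Step 4. The cycloaddition may be sluggish on the acceptor-substituted furan, the endoperoxide may fragment by other pathways, or over-oxidation and sensitiser bleaching may intervene. Fallback, setting out from 8: a dark, non-photochemical oxidative ring opening with NaClO2 and NaH2PO4 in tBuOH/H2O at rt, known for 2-alkylfurans, should give the cis γ-keto acid, which closes to the lactol and rejoins the route at 10.

Further compounds
F1 | step 5 | racemic (E)-2-(15-carboxy-1-hydroxypentadecyl)-3-methylbut-2-enedioic acid | C/C(C(=O)O)=C(\C(=O)O)C(O)CCCCCCCCCCCCCCC(=O)O
F2 | step 5 | racemic 2-(14-carboxytetradecyl)-4-methyl-5-oxo-2,5-dihydrofuran-3-carboxylic acid | CC1=C(C(=O)O)C(CCCCCCCCCCCCCCC(=O)O)OC1=O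
F3 | step 5 | (S)-2-(14-carboxytetradecyl)-4-methyl-5-oxo-2,5-dihydrofuran-3-carboxylic acid | CC1=C(C(=O)O)[C@H](CCCCCCCCCCCCCCC(=O)O)OC1=O
F4 | step 2 | methyl 2-(15-methoxy-15-oxopentadecyl)-4-methylidene-4,5-dihydrofuran-3-carboxylate | COC(=O)C1=C(CCCCCCCCCCCCCCC(=O)OC)OCC1=C
F0 | step 4 | none | none
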